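**Retrosynthetic overview**
- The tetronic acid ring is closed last by Dieckmann condensation of an (E)-enol propanoate; that enol ester comes from a cis-selective (Ando-type) Horner–Wadsworth–Emmons reaction of an α-methyl aldehyde.
- The only stereocentre is bought: Negishi sp3–sp2 coupling of the zinc reagent of methyl (R)-3-bromo-2-methylpropanoate (Roche-ester series) with an (E,E)-dienyl iodide.
- The dienyl iodide comes from a bis-furan propanol by oxidation/Wittig (E-enal) and Takai iodo-olefination.
- Key ring: the central 3,4-disubstituted furan, by Diels–Alder/retro-Diels–Alder reaction of 4-phenyloxazole with a 3-furylmethyl alkyne (loss of benzonitrile); the alkyne comes from 3-(bromomethyl)furan and pent-4-yn-1-ol.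
- Ring order: 3-furyl ring bought, then central furan (step 2), then tetronic acid (step 9).

Assumption: the SMILES is taken literally, i.e. S at the methyl-bearing carbon, an (E,E)-diene, and a 5E exocyclic enol-ether alkene (side chain on the C4–OH side of the ring).

**Route**

Step 1
Reactants: 1 3-(bromomethyl)furan; 2 pent-4-yn-1-ol
Product: 4 6-(furan-3-yl)hex-4-yn-1-ol, via bis-bromomagnesium acetylide-alkoxide 3 (not isolated)
Conditions: EtMgBr (2.1 equiv), THF, 0 → 40 °C; then CuBr·SMe2 (5 mol%), 1, 0 °C → rt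
Reagents that add atoms: none
Why: Copper-catalysed SN2 coupling of an alkynyl Grignard reagent with a furylmethyl (allylic/benzylic-type) bromide, in which the magnesium alkoxide is too poor a nucleophile to compete, so the alcohol needs no protection.

Step 2
Reactants: 4 6-(furan-3-yl)hex-4-yn-1-ol; 5 4-phenyl-1,3-oxazole
Product: 7 3-[4-(furan-3-ylmethyl)furan-3-yl]propan-1-ol, via oxa-aza-norbornadiene cycloadduct 6 (not isolated)
Conditions: 5 (3 equiv), neat, hydroquinone (cat.), sealed tube, 220 °C, 24 h
Reagents that add atoms: none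
Why: Oxazole–alkyne Diels–Alder/retro-Diels–Alder sequence in which the oxazole reacts as a 2-azadiene across C2/C5 and the bicyclic adduct (either regioisomer) expels benzonitrile, leaving a furan whose 3- and 4-substituents are the two alkyne substituents; no stereocentre is formed.

Step 3
Reactants: 7 3-[4-(furan-3-ylmethyl)furan-3-yl]propan-1-ol; 8 2-(triphenyl-λ5-phosphanylidene)propanal
Product: 10 (2E)-5-[4-(furan-3-ylmethyl)furan-3-yl]-2-methylpent-2-enal, via 3-[4-(furan-3-ylmethyl)furan-3-yl]propanal 9 (not isolated)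
Conditions: TEMPO (10 mol%), PhI(OAc)2 (1.1 equiv), CH2Cl2, rt; then 8 (1.3 equiv), PhMe, 80 °C
Reagents that add atoms: none
Why: One-pot oxidation–Wittig reaction: the TEMPO/PhI(OAc)2 oxidation stops at the aldehyde and tolerates furans, and the stabilised formyl ylide gives the (E)-trisubstituted enal under thermodynamic control.

Step 4
Reactants: 10 (2E)-5-[4-(furan-3-ylmethyl)furan-3-yl]-2-methylpent-2-enal
Product: 11 3-(furan-3-ylmethyl)-4-[(3E,5E)-6-iodo-4-methylhexa-3,5-dien-1-yl]furan
Conditions: CrCl2 (6 equiv), CHI3 (2 equiv), THF/1,4-dioxane, 0 °C → rt, dark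
Reagents that add atoms: iodoform, IC(I)I
Why: Takai olefination, in which the gem-dichromium species from CHI3 adds 1,2 to the enal and eliminates to the (E)-vinyl iodide while the existing trisubstituted alkene keeps its geometry.

Step 5
Reactants: 11 3-(furan-3-ylmethyl)-4-[(3E,5E)-6-iodo-4-methylhexa-3,5-dien-1-yl]furan; 12 methyl (2R)-3-bromo-2-methylpropanoate
Product: 14 methyl (2S,4E,6E)-9-[4-(furan-3-ylmethyl)furan-3-yl]-2,6-dimethylnona-4,6-dienoate, via alkylzinc bromide 13 (not isolated)
Conditions: 12, Zn dust (I2-activated), LiCl, THF, 40 °C; then 11, Pd(PPh3)4 (5 mol%), THF/DMA, rt → 40 °C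
Reagents that add atoms: none
Why: Negishi sp3–sp2 cross-coupling in which zinc inserts into the C–Br bond one carbon away from the bought stereocentre and zerovalent palladium joins the alkylzinc to the dienyl iodide with retention of both alkene geometries; the descriptor changes from R to S only because CH2Br outranks CO2Me whereas the new allylic CH2 does not.

Step 6
Reactants: 14 methyl (2S,4E,6E)-9-[4-(furan-3-ylmethyl)furan-3-yl]-2,6-dimethylnona-4,6-dienoate
Product: 15 (2S,4E,6E)-9-[4-(furan-3-ylmethyl)furan-3-yl]-2,6-dimethylnona-4,6-dienal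
Conditions: (Me2CHCH2)2AlH (1.1 equiv), CH2Cl2, −78 °C; MeOH, then aq. potassium sodium tartrate; crude aldehyde used at once
Reagents that add atoms: none
Why: Partial hydride reduction of the ester, in which the tetrahedral aluminium hemiacetal survives at −78 °C until the quench, so the aldehyde is released without over-reduction or epimerisation of the α-stereocentre.

Step 7
Reactants: 16 ethyl glyoxylate (50% in PhMe); 17 diphenyl phosphite
Product: 19 ethyl 2-(diphenoxyphosphoryl)-2-(propanoyloxy)acetate, via ethyl 2-(diphenoxyphosphoryl)-2-hydroxyacetate 18 (not isolated)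
Conditions: PhMe, 60 °C; then (EtCO)2O, pyridine, DMAP (cat.), 0 °C → rt
Reagents that add atoms: propanoic anhydride, CCC(=O)OC(=O)CC
Why: Pudovik addition of the P–H bond to the glyoxylate aldehyde followed by O-acylation in the same flask, kept free of strong base to avoid phospha-Brook rearrangement; the stereocentre of 19 is racemic and is destroyed in step 8.

Step 8
Reactants: 15 (2S,4E,6E)-9-[4-(furan-3-ylmethyl)furan-3-yl]-2,6-dimethylnona-4,6-dienal; 19 ethyl 2-(diphenoxyphosphoryl)-2-(propanoyloxy)acetate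
Product: 20 ethyl (2E,4S,6E,8E)-11-[4-(furan-3-ylmethyl)furan-3-yl]-4,8-dimethyl-2-(propanoyloxy)undeca-2,6,8-trienoate
Conditions: 19 (1.3 equiv), NaI, DBU, THF, −78 → 0 °C
Reagents that add atoms: none
Why: Ando-type Horner–Wadsworth–Emmons olefination, in which the electron-poor diaryl phosphonate makes the kinetically formed oxaphosphetane collapse before it equilibrates and so places the aldehyde residue cis to the ester group (2E by CIP, since the acyloxy oxygen outranks the ester carbon); this selectivity is argued by analogy with diaryl phosphonopropanoates and phosphonoglycinates and is untested for this reagent, and the mild base leaves the α-stereocentre of 15 intact.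

Step 9
Reactants: 20 ethyl (2E,4S,6E,8E)-11-[4-(furan-3-ylmethyl)furan-3-yl]-4,8-dimethyl-2-(propanoyloxy)undeca-2,6,8-trienoate
Product: 21 (5E)-5-{(2S,4E,6E)-9-[4-(furan-3-ylmethyl)furan-3-yl]-2,6-dimethylnona-4,6-dien-1-ylidene}-4-hydroxy-3-methylfuran-2(5H)-one
Conditions: LiN(SiMe3)2 (2.5 equiv), THF, −78 → −20 °C; cold 0.5 M HCl; light excluded
Reagents that add atoms: none
Why: Dieckmann (intramolecular Claisen) condensation, in which the unhindered propanoate α-carbon is deprotonated in preference to the hindered γ-C–H at the stereocentre, attacks the ethyl ester 5-exo-trig and the product is held as the tetronate anion; the enol-ester C=C is not touched, so its geometry becomes the 5E exocyclic alkene and the stereocentre stays S.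

**Compound list**

1 | 3-(bromomethyl)furan | BrCc1ccoc1 | starting material
2 | pent-4-yn-1-ol | C#CCCCO | starting material
3 | bromo{5-[(bromomagnesio)oxy]pent-1-yn-1-yl}magnesium | Br[Mg]C#CCCCO[Mg]Br | intermediate (not isolated)
4 | 6-(furan-3-yl)hex-4-yn-1-ol | OCCCC#CCc1ccoc1 | intermediate
5 | 4-phenyl-1,3-oxazole | c1ccccc1-c1cocn1 | starting material
6 | 3-[5-(furan-3-ylmethyl)-3-phenyl-7-oxa-2-azabicyclo[2.2.1]hepta-2,5-dien-6-yl]propan-1-ol (racemic; the regioisomeric adduct gives the same furan) | OCCCC1=C(Cc2ccoc2)C2OC1N=C2c1ccccc1 | intermediate (not isolated)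
7 | 3-[4-(furan-3-ylmethyl)furan-3-yl]propan-1-ol | OCCCc1cocc1Cc1ccoc1 | intermediate
8 | 2-(triphenyl-λ5-phosphanylidene)propanal | CC(C=O)=P(c1ccccc1)(c1ccccc1)c1ccccc1 | starting material
9 | 3-[4-(furan-3-ylmethyl)furan-3-yl]propanal | O=CCCc1cocc1Cc1ccoc1 | intermediate (not isolated)
10 | (2E)-5-[4-(furan-3-ylmethyl)furan-3-yl]-2-methylpent-2-enal | O=C/C(C)=C/CCc1cocc1Cc1ccoc1 | intermediate
11 | 3-(furan-3-ylmethyl)-4-[(3E,5E)-6-iodo-4-methylhexa-3,5-dien-1-yl]furan | I/C=C/C(C)=C/CCc1cocc1Cc1ccoc1 | intermediate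
12 | methyl (2R)-3-bromo-2-methylpropanoate | COC(=O)[C@@H](C)CBr | starting material
13 | bromo[(2R)-3-methoxy-2-methyl-3-oxopropyl]zinc | COC(=O)[C@@H](C)C[Zn]Br | intermediate (not isolated)
14 | methyl (2S,4E,6E)-9-[4-(furan-3-ylmethyl)furan-3-yl]-2,6-dimethylnona-4,6-dienoate | COC(=O)[C@@H](C)C/C=C/C(C)=C/CCc1cocc1Cc1ccoc1 | intermediate
15 | (2S,4E,6E)-9-[4-(furan-3-ylmethyl)furan-3-yl]-2,6-dimethylnona-4,6-dienal | O=C[C@@H](C)C/C=C/C(C)=C/CCc1cocc1Cc1ccoc1 | intermediate
16 | ethyl glyoxylate (ethyl 2-oxoacetate) | CCOC(=O)C=O | starting material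
17 | diphenyl phosphite (diphenyl phosphonate) | O=[PH](Oc1ccccc1)Oc1ccccc1 | starting material
18 | ethyl 2-(diphenoxyphosphoryl)-2-hydroxyacetate (racemic) | CCOC(=O)C(O)P(=O)(Oc1ccccc1)Oc1ccccc1 | intermediate (not isolated)
19 | ethyl 2-(diphenoxyphosphoryl)-2-(propanoyloxy)acetate (racemic) | CCOC(=O)C(OC(=O)CC)P(=O)(Oc1ccccc1)Oc1ccccc1 | intermediate
20 | ethyl (2E,4S,6E,8E)-11-[4-(furan-3-ylmethyl)furan-3-yl]-4,8-dimethyl-2-(propanoyloxy)undeca-2,6,8-trienoate | CCOC(=O)/C(=C\[C@@H](C)C/C=C/C(C)=C/CCc1cocc1Cc1ccoc1)OC(=O)CC | intermediate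
21 | (5E)-5-{(2S,4E,6E)-9-[4-(furan-3-ylmethyl)furan-3-yl]-2,6-dimethylnona-4,6-dien-1-ylidene}-4-hydroxy-3-methylfuran-2(5H)-one | CC1=C(O)/C(=C\[C@@H](C)C/C=C/C(C)=C/CCc2cocc2Cc2ccoc2)OC1=O | target

**Step count**

Total step count: 9. Longest linear sequence: 8 (steps 1 to 6, then 8 and 9; step 7 makes the phosphonate).

**Steps most likely to fail**

Step 2 is the first risk: an unactivated dialkyl alkyne needs about 220 °C to add the oxazole, and the reaction may stall or char the furans. The fallback activates the dienophile with a carbonyl group that is deleted afterwards. It sets out from the bis-Grignard 3, which is added to furan-3-carbaldehyde (THF, 0 °C) to give 1-(furan-3-yl)hex-2-yne-1,6-diol F1. MnO2 (CH2Cl2, rt) oxidises only the propargylic-furylic carbinol, giving 1-(furan-3-yl)-6-hydroxyhex-2-yn-1-one F2. This electron-poor ynone takes up 5 at about 130 °C (PhMe, sealed tube), and the cycloadduct 3-[5-(furan-3-carbonyl)-3-phenyl-7-oxa-2-azabicyclo[2.2.1]hepta-2,5-dien-6-yl]propan-1-ol F3 loses benzonitrile to give (furan-3-yl)[4-(3-hydroxypropyl)furan-3-yl]methanone F4. Wolff–Kishner reduction (N2H4·H2O, KOH, diethylene glycol, 130 → 200 °C) through the hydrazone 3-{4-[(furan-3-yl)(hydrazinylidene)methyl]furan-3-yl}propan-1-ol F5 removes the ketone, and the fallback comes back to the route at 7.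

Step 8 is the second risk: the 2E geometry is contra-thermodynamic and rests on kinetic control with a phosphonate that has no direct precedent. The fallback sets the geometry photochemically at the end instead. It sets out from 15, which is olefinated with 19 to whatever E/Z ratio results. The (2Z)-enol ester ethyl (2Z,4S,6E,8E)-11-[4-(furan-3-ylmethyl)furan-3-yl]-4,8-dimethyl-2-(propanoyloxy)undeca-2,6,8-trienoate F6 is cyclised exactly as in step 9 to (5Z)-5-{(2S,4E,6E)-9-[4-(furan-3-ylmethyl)furan-3-yl]-2,6-dimethylnona-4,6-dien-1-ylidene}-4-hydroxy-3-methylfuran-2(5H)-one F7. Irradiation of F7 (λ ≥ 300 nm, MeCN, Pyrex, where the diene should not absorb) gives an E/Z photostationary mixture; the E isomer is separated by reverse-phase HPLC and F7 is recycled. The fallback comes back to the route at 21.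

Step 9 is the third risk: the amide base may cleave the enol ester or deprotonate at the γ-position, which would scramble the alkene and the stereocentre. The fallback closes the ring before the olefination. It sets out from 19, which has no sensitive functionality and is cyclised with LiN(SiMe3)2 (THF, −78 → 0 °C) to 5-(diphenoxyphosphoryl)-4-hydroxy-3-methylfuran-2(5H)-one F8. The dianion of F8 (2.2 equiv LiN(SiMe3)2, THF, −78 °C) is condensed with aldehyde 15 in a Horner–Wadsworth–Emmons reaction; the same kinetic argument as in step 8 predicts the 5E alkene, though this is unverified for the cyclic phosphonate. The fallback comes back to the route at 21.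

**Further compounds**

F1 | step 2 | 1-(furan-3-yl)hex-2-yne-1,6-diol (racemic) | OCCCC#CC(O)c1ccoc1
F2 | step 2 | 1-(furan-3-yl)-6-hydroxyhex-2-yn-1-one | OCCCC#CC(=O)c1ccoc1
F3 | step 2 | 3-[5-(furan-3-carbonyl)-3-phenyl-7-oxa-2-azabicyclo[2.2.1]hepta-2,5-dien-6-yl]propan-1-ol (racemic) | OCCCC1=C(C(=O)c2ccoc2)C2OC1N=C2c1ccccc1
F4 | step 2 | (furan-3-yl)[4-(3-hydroxypropyl)furan-3-yl]methanone | OCCCc1cocc1C(=O)c1ccoc1
F5 | step 2 | 3-{4-[(furan-3-yl)(hydrazinylidene)methyl]furan-3-yl}propan-1-ol | NN=C(c1ccoc1)c1cocc1CCCO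
F6 | step 8 | ethyl (2Z,4S,6E,8E)-11-[4-(furan-3-ylmethyl)furan-3-yl]-4,8-dimethyl-2-(propanoyloxy)undeca-2,6,8-trienoate | CCOC(=O)/C(=C/[C@@H](C)C/C=C/C(C)=C/CCc1cocc1Cc1ccoc1)OC(=O)CC
F7 | step 8 | (5Z)-5-{(2S,4E,6E)-9-[4-(furan-3-ylmethyl)furan-3-yl]-2,6-dimethylnona-4,6-dien-1-ylidene}-4-hydroxy-3-methylfuran-2(5H)-one | CC1=C(O)/C(=C/[C@@H](C)C/C=C/C(C)=C/CCc2cocc2Cc2ccoc2)OC1=O
F8 | step 9 | 5-(diphenoxyphosphoryl)-4-hydroxy-3-methylfuran-2(5H)-one (racemic) | CC1=C(O)C(OC1=O)P(=O)(Oc1ccccc1)Oc1ccccc1
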